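## The problem

The target 15 is a spiro compound. One carbon is shared by a γ-lactam (ring B, fused to the methoxybenzene ring A) and by a 2H-naphtho[1,8-bc]furan, whose five-membered ether ring C bridges the peri positions of a naphthalene (ring D carries the hydroxyl, ring E the methyl). That carbon bears the lactam nitrogen, the ether oxygen, C7a of ring A and C2a' of the naphthalene.

It is the only stereocentre, it is fully substituted, and nothing else in the molecule can relay configuration to it. It must therefore be set by an external chiral agent and then carried through every later bond change without becoming planar.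

As an N-acyl N,O-ketal flanked by two arenes it can ionise under acid. Under base the free 3'-hydroxyl next to it can expel the ether oxygen or the amide nitrogen through an ortho-quinone methide. Either event would racemise the compound.

The centre is crowded: ring A is substituted on both sides of its point of attachment (OMe and the lactam carbonyl), and the naphthalene is substituted at the ortho position (OH) and the peri position (ether O). The aryl C–O bond of ring C must be made on a naphthalene that is commercially available only without the peri oxygen. The naphthol is easily oxidised and must stay masked until the end.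

The feature that opens the key step is the N–C(=O) unit between the spiro carbon and the ortho carbon of ring A. Read as an isocyanate, its nitrogen can be delivered by a Curtius shift of a carboxyl group on the spiro carbon, and its carbon can be joined to an ortho C–Br carbon of ring A. The labile N,O-ketal is then stored as an α-aryloxy carboxylic acid that cannot ionise.

## Retrosynthesis

**15 ⇒ 14 ⇒ 12 + 13.** The two O–Si bonds are cut first, so that the free naphthol next to the spiro carbon appears only in the last step under buffered fluoride. The N–CH2 bond is cut next, giving N-unsubstituted lactam 12 and commercially available iodide 13. The side chain cannot be carried earlier, because the nitrogen itself only enters the molecule in the key step. The forward reaction must alkylate a hindered lactam nitrogen without touching the aryl silyl ether.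

**12 ⇒ 11 ⇒ 10 (key disconnection).** The bond between the lactam carbonyl carbon and ring A is cut, giving isocyanate 11 with an ortho C–Br bond. The N–C(spiro) bond is then cut by reversing a Curtius shift, giving acyl azide 10. The neighbouring cuts at the spiro C–N or spiro C–O bond would form the stereocentre by capture of a planar N-acyliminium or oxocarbenium ion, with no handle for absolute control. The chosen cut never passes through such an ion. Compound 10 has neither ring B nor the N,O-ketal. The forward reaction needs retention in the 1,2-shift and capture of the isocyanate carbon by an aryl–nickel bond before anything else reaches it.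

**10 ⇒ 9 ⇒ 8.** These are functional-group changes: acyl azide from acid 9, acid from tert-butyl ester 8. A tert-butyl ester is chosen because it is removed by acid. Hydroxide would strip the aryl silyl ether and expose the naphthoxide next to the stereocentre. The bulky ester also cannot lactonise onto the naphthol at the Friedel–Crafts stage.

**8 ⇒ 7.** The aryl C8a'–O bond of ring C is cut, leaving tertiary alcohol 7 with an unfunctionalised peri C–H. The other C–O bond of ring C (oxygen to the quaternary carbon) is the poorer cut: its closure would be an SN1 reaction at a diaryl carbinol and would lose the configuration, and it would need a peri-oxygenated naphthalene that is not at hand. The forward reaction must functionalise the peri C–H while the carbinol C–O bond stays intact. Only that C–H is within reach, because ring A has no ortho hydrogen and C2 of the naphthalene carries oxygen.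

**7 ⇒ 6 ⇒ 4 + 5.** The silyl group is removed, then the bond between the carbinol carbon and C1 of the naphthalene is cut: a Friedel–Crafts hydroxyalkylation of 6-methylnaphthalen-2-ol 5 with keto ester 4. The reverse polarity (an aryl metal of ring A adding to a naphthyl glyoxylate) would need a benzyne-prone aryllithium and has no catalytic asymmetric version. The Friedel–Crafts reaction uses the innate nucleophilic site of a 2-naphthol and belongs to a known class of catalytic asymmetric reactions. The whole carbon skeleton of 9 comes from two simple pieces; the price is enantiofacial control at a hindered ketone.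

**4 ⇒ 3 ⇒ 1 + 2.** The aryl–C(=O) bond is cut. 3-Bromoanisole 1 is lithiated between its two substituents to aryllithium 3, which is acylated by di-tert-butyl oxalate 2. One step gives the 1,2,3-pattern of ring A with bromine already ortho to the future spiro carbon.

## Roads not taken

**Alternative 1:** The cut is the C2a'–C3' bond of ring D, which opens that ring to a 3-oxopropyl chain on a spiro benzofuran-3-one, aldehyde A1. In the forward step a triazolium-derived N-heterocyclic carbene turns the aldehyde into an acyl-anion equivalent that adds to the benzofuranone ketone (6-exo crossed benzoin), giving α-ketol A2. Dehydration and tautomerisation would then give the naphthol.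
- Merits: intramolecular benzoin additions to ketones are reliable. The ether oxygen of ring C comes from an ordinary phenol, so no peri C–H etherification is needed. The naphthol appears late.
- Weak points: the spiro stereocentre must already exist in A1, as an N,O-ketal next to a ketone, and this plan offers no way to make it in one absolute configuration. That centre is more electrophilic and more easily opened than anything in the chosen route. The tertiary α-ketol A2 must then be dehydrated under acid beside the N,O-ketal, where ionisation and α-ketol shifts threaten.
- Comparison: Alternative 1 is better on ring C, since it avoids both the hindered Friedel–Crafts step and the peri etherification. The chosen plan sets against this a defined origin of configuration (a catalytic hydroxyalkylation) and a stereocentre that stays a non-ionisable acid derivative until nitrogen arrives with retention.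

**Alternative 2:** The cuts are the spiro C–O bond of ring C and the C2a'–C8b' bond. Ring C is assembled from ylidene isoindolinone A3 and 5-methylcyclohexane-1,3-dione A4. Mn(OAc)3 oxidises A4 to a radical that adds to the β-carbon of A3; the α-amido radical is oxidised to an N-acyliminium ion, which the enol oxygen captures to give A5.
- Merits: one step builds ring C and the N,O-ketal from two simple pieces. The oxygen at C8a' comes with the dione, and dihydrofuran annulation of 1,3-diones with trivalent manganese is well precedented. Here it is stronger than the chosen plan, whose step 4 transfers a known etherification to a peri position.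
- Weak points: the spiro centre forms by capture of a planar cation with nothing to control its face, so A5 is racemic at that centre and a mixture at two others. Ring D is still missing: two carbons must be added between the ester and ketone carbons, the ring closed, and both carbocycles dehydrogenated to the naphthol, all with the acid-labile N,O-ketal in place.
- Comparison: the spiro core is reached faster, but the plan has no absolute control and a long oxidation-level adjustment. The chosen plan carries the arene at its final oxidation level and sets the configuration once.

**Alternative 3:** Ring A is cut at three C–C bonds (C3a–C7a, C4–C5, C6–C7), giving diyne A6 (a methoxyethynyl group on the spiro carbon and an N-propioloyl group) and acetylene A7. Cp*RuCl(cod) couples the tethered diyne to a ruthenacycle, A7 inserts, and reductive elimination closes ring A and ring B at once. The product A8 is identical with 14.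
- Merits: very convergent. Amide-tethered 1,6-diynes are good cyclotrimerisation substrates. No addition to a hindered ketone and no hindered aryl bromide is needed, and the product is one step from 15. In precedent and convergence of the key step this road is at least as good as the chosen one.
- Weak points: A6 carries the stereocentre as a propargylic N,O-ketal with an ynol ether. This is the most ionisable form the centre could take, and no asymmetric route to it is evident. Ynol ethers are acid-sensitive and may oligomerise on ruthenium. Ring C with its peri ether must be made anyway.
- Comparison: the chosen plan has to set against this convergence the safekeeping of configuration (acid, acyl azide, isocyanate, lactam; never a free N,O-ketal with a leaving group) and the stereospecific introduction of nitrogen.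

Key step: step 7

Remark on the chemistry (assumption): the sense of induction of the quinine-derived squaramide with keto ester 4 cannot be predicted with confidence. The route is written for the catalyst that gives (S)-6; if the opposite sense is found, the quinidine-derived pseudoenantiomer is used and nothing else changes. The configuration of 6 is to be secured (anomalous dispersion of the bromide) before going on.

## Route

**Step 1**
Reactants: 1 3-bromoanisole; 2 di-tert-butyl oxalate
Product: 4 tert-butyl 2-(2-bromo-6-methoxyphenyl)-2-oxoacetate, via 2-bromo-6-methoxyphenyllithium 3 (not isolated)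
Conditions: LiN(iPr)2, THF, −78 °C; then transfer into 2 (2 equiv), THF, −78 °C; NH4Cl aq
Reagents that add atoms: none
Why: Directed ortho-lithiation: the hydrogen between OMe and Br is the most acidic, and LiN(iPr)2 removes it at −78 °C without bromine–lithium exchange or benzyne formation. Acylation of the aryllithium with excess oxalate (inverse addition) stops at the keto ester because the tetrahedral adduct persists at −78 °C.

**Step 2**
Reactants: 4 tert-butyl 2-(2-bromo-6-methoxyphenyl)-2-oxoacetate; 5 6-methylnaphthalen-2-ol
Product: 6 tert-butyl (2S)-2-(2-bromo-6-methoxyphenyl)-2-hydroxy-2-(2-hydroxy-6-methylnaphthalen-1-yl)acetate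
Conditions: quinine-derived 3,5-bis(trifluoromethyl)phenyl squaramide (10–20 mol %), 4 Å molecular sieves, toluene, 0 °C → rt
Reagents that add atoms: none
Why: Catalytic asymmetric Friedel–Crafts hydroxyalkylation of a 2-naphthol with an α-keto ester under bifunctional cinchona squaramide catalysis: the quinuclidine nitrogen activates the naphthol O–H, the squaramide N–H bonds hold the 1,2-dicarbonyl unit, and C1 of the naphthol, its innate nucleophilic site, adds to the ketone. The stereocentre is set by the catalyst-controlled choice of the ketone face (taken as S, see the remark); the tert-butyl ester cannot lactonise onto the naphthol.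

**Step 3**
Reactants: 6 tert-butyl (2S)-2-(2-bromo-6-methoxyphenyl)-2-hydroxy-2-(2-hydroxy-6-methylnaphthalen-1-yl)acetate
Product: 7 tert-butyl (2S)-2-(2-bromo-6-methoxyphenyl)-2-[2-(tert-butyldimethylsilyloxy)-6-methylnaphthalen-1-yl]-2-hydroxyacetate
Conditions: TBSCl, imidazole, DMF, rt
Reagents that add atoms: tert-butyldimethylsilyl chloride CC(C)(C)[Si](C)(C)Cl
Why: Silylation of the phenolic hydroxyl; the tertiary diaryl carbinol is too hindered to react. The silyl ether shields the naphthol from PhI(OAc)2 in step 4 and shuts off retro-Friedel–Crafts and ortho-quinone methide pathways that would erode the configuration.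

**Step 4**
Reactants: 7 tert-butyl (2S)-2-(2-bromo-6-methoxyphenyl)-2-[2-(tert-butyldimethylsilyloxy)-6-methylnaphthalen-1-yl]-2-hydroxyacetate
Product: 8 tert-butyl (2S)-2-(2-bromo-6-methoxyphenyl)-3-(tert-butyldimethylsilyloxy)-7-methyl-2H-naphtho[1,8-bc]furan-2-carboxylate
Conditions: Pd(OAc)2 (10 mol %), PhI(OAc)2 (1.5 equiv), Li2HPO4 (2 equiv), C6F6, 100 °C
Reagents that add atoms: none
Why: Hydroxyl-directed C–H activation/C–O cyclisation under Pd(OAc)2/PhI(OAc)2: the palladium alkoxide of the tertiary alcohol palladates the peri C8–H through a six-membered palladacycle, the same ring size as in the known closures of tertiary alcohols onto ortho C–H bonds; oxidation to tetravalent palladium and C–O reductive elimination close ring C. No bond to the stereocentre is broken, so the configuration is retained; ring A has no ortho hydrogen and C2 of the naphthalene is blocked, so no other aryl C–H is within reach.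

**Step 5**
Reactants: 8 tert-butyl (2S)-2-(2-bromo-6-methoxyphenyl)-3-(tert-butyldimethylsilyloxy)-7-methyl-2H-naphtho[1,8-bc]furan-2-carboxylate
Product: 9 (2S)-2-(2-bromo-6-methoxyphenyl)-3-(tert-butyldimethylsilyloxy)-7-methyl-2H-naphtho[1,8-bc]furan-2-carboxylic acid
Conditions: CF3CO2H, CH2Cl2, 0 °C → rt
Reagents that add atoms: none
Why: Acidolysis of a tert-butyl ester by alkyl–oxygen cleavage (loss of isobutene), which is insensitive to crowding at the acyl carbon and needs no base, so the aryl silyl ether stays on. The α-carboxyl group disfavours ionisation of the neighbouring C–O bond, so the stereocentre should be safe.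

**Step 6**
Reactants: 9 (2S)-2-(2-bromo-6-methoxyphenyl)-3-(tert-butyldimethylsilyloxy)-7-methyl-2H-naphtho[1,8-bc]furan-2-carboxylic acid
Product: 10 (2S)-2-(2-bromo-6-methoxyphenyl)-3-(tert-butyldimethylsilyloxy)-7-methyl-2H-naphtho[1,8-bc]furan-2-carbonyl azide
Conditions: (PhO)2P(O)N3, Et3N, toluene, 0 °C → rt; cold aqueous work-up, no heating
Reagents that add atoms: diphenylphosphoryl azide [N-]=[N+]=NP(=O)(Oc1ccccc1)Oc1ccccc1
Why: Acyl azide formation with diphenylphosphoryl azide through the mixed carboxylic–phosphoric anhydride; at or below room temperature the azide should not yet rearrange. The cold aqueous work-up removes ammonium and phosphate salts that would otherwise intercept the isocyanate or the nickel catalyst in step 7.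

**Step 7**
Reactants: 10 (2S)-2-(2-bromo-6-methoxyphenyl)-3-(tert-butyldimethylsilyloxy)-7-methyl-2H-naphtho[1,8-bc]furan-2-carbonyl azide
Product: 12 (1R)-3'-(tert-butyldimethylsilyloxy)-7-methoxy-7'-methylspiro[isoindoline-1,2'-naphtho[1,8-bc]furan]-3-one, via isocyanate 11 (not isolated)
Conditions: toluene, 80 °C (loss of N2); then Ni(cod)2 (20 mol %), 2,2'-bipyridine (24 mol %), Mn powder (2 equiv), DMF, rt → 50 °C, strictly anhydrous; NH4Cl aq
Reagents that add atoms: none
Why: On warming, 10 loses N2 in a concerted Curtius rearrangement in which the quaternary carbon migrates from the carbonyl carbon to nitrogen with retention, so the configuration set in step 2 passes unchanged into isocyanate 11 (the descriptor becomes R in 12 only because ring A loses bromine in the priority ranking). Zerovalent nickel–bipyridine then inserts into the ortho C–Br bond of ring A, the aryl–nickel bond adds across the C=N bond of the neighbouring isocyanate, and manganese reduces the nickel amidate back to zerovalent nickel; aqueous work-up protonates the amidate. The closest known reaction type is the nickel-catalysed reductive amidation of organic halides with isocyanates using a metal powder as terminal reductant, here run intramolecularly after the known Curtius route from α-alkoxy acids to N,O-acetal isocyanates. Ring B closes as a five-membered ring: 5-exo-dig with respect to the C=O bond of the cumulene (5-endo with respect to C=N), giving the same delocalised amidate either way. No new stereocentre is formed. The selectivity needed is capture of the isocyanate carbon by the aryl–nickel bond rather than by outside nucleophiles or a second isocyanate; the substrate secures it by holding C–Br and N=C=O in a 1,4-relationship on a rigid quaternary carbon. The naphthol is silylated so it cannot add to the isocyanate, and ring C with its ether oxygen is already in place.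

**Step 8**
Reactants: 12 (1R)-3'-(tert-butyldimethylsilyloxy)-7-methoxy-7'-methylspiro[isoindoline-1,2'-naphtho[1,8-bc]furan]-3-one; 13 tert-butyl(2-iodoethoxy)dimethylsilane
Product: 14 (1R)-3'-(tert-butyldimethylsilyloxy)-2-[2-(tert-butyldimethylsilyloxy)ethyl]-7-methoxy-7'-methylspiro[isoindoline-1,2'-naphtho[1,8-bc]furan]-3-one
Conditions: KN(SiMe3)2, THF–DMF, 0 °C; then 13, 0 °C → rt
Reagents that add atoms: none
Why: SN2 N-alkylation of the lactam potassium salt with a primary iodide; for a lactam anion and an alkyl iodide in a dipolar medium nitrogen is the preferred site. A non-nucleophilic silylamide base at low temperature is chosen because hydroxide or hydride bases in DMF would strip the aryl silyl ether.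

**Step 9**
Reactants: 14 (1R)-3'-(tert-butyldimethylsilyloxy)-2-[2-(tert-butyldimethylsilyloxy)ethyl]-7-methoxy-7'-methylspiro[isoindoline-1,2'-naphtho[1,8-bc]furan]-3-one
Product: 15 (1S)-3'-hydroxy-2-(2-hydroxyethyl)-7-methoxy-7'-methylspiro[isoindoline-1,2'-naphtho[1,8-bc]furan]-3-one
Conditions: Bu4NF, AcOH (1:1), THF, 0 °C → rt
Reagents that add atoms: none
Why: Fluoride cleavage of both Si–O bonds (the descriptor returns to S only through the priority change). Acetic acid buffers the medium so that the naphthol is released as the neutral phenol; a free naphthoxide next to the spiro carbon could expel the ether oxygen or the amide nitrogen via an ortho-quinone methide and re-close with loss of configuration.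

## Compound list

1 | 3-bromoanisole (1-bromo-3-methoxybenzene) | COc1cccc(Br)c1 | starting material
2 | di-tert-butyl oxalate | CC(C)(C)OC(=O)C(=O)OC(C)(C)C | starting material
3 | 2-bromo-6-methoxyphenyllithium | COc1cccc(Br)c1[Li] | intermediate (not isolated)
4 | tert-butyl 2-(2-bromo-6-methoxyphenyl)-2-oxoacetate | COc1cccc(Br)c1C(=O)C(=O)OC(C)(C)C | intermediate
5 | 6-methylnaphthalen-2-ol | Cc1ccc2cc(O)ccc2c1 | starting material
6 | tert-butyl (2S)-2-(2-bromo-6-methoxyphenyl)-2-hydroxy-2-(2-hydroxy-6-methylnaphthalen-1-yl)acetate | COc1cccc(Br)c1[C@](O)(C(=O)OC(C)(C)C)c1c(O)ccc2cc(C)ccc12 | intermediate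
7 | tert-butyl (2S)-2-(2-bromo-6-methoxyphenyl)-2-[2-(tert-butyldimethylsilyloxy)-6-methylnaphthalen-1-yl]-2-hydroxyacetate | COc1cccc(Br)c1[C@](O)(C(=O)OC(C)(C)C)c1c(O[Si](C)(C)C(C)(C)C)ccc2cc(C)ccc12 | intermediate
8 | tert-butyl (2S)-2-(2-bromo-6-methoxyphenyl)-3-(tert-butyldimethylsilyloxy)-7-methyl-2H-naphtho[1,8-bc]furan-2-carboxylate | COc1cccc(Br)c1[C@]1(Oc2cc(C)cc3ccc(O[Si](C)(C)C(C)(C)C)c1c23)C(=O)OC(C)(C)C | intermediate
9 | (2S)-2-(2-bromo-6-methoxyphenyl)-3-(tert-butyldimethylsilyloxy)-7-methyl-2H-naphtho[1,8-bc]furan-2-carboxylic acid | COc1cccc(Br)c1[C@]1(Oc2cc(C)cc3ccc(O[Si](C)(C)C(C)(C)C)c1c23)C(=O)O | intermediate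
10 | (2S)-2-(2-bromo-6-methoxyphenyl)-3-(tert-butyldimethylsilyloxy)-7-methyl-2H-naphtho[1,8-bc]furan-2-carbonyl azide | COc1cccc(Br)c1[C@]1(Oc2cc(C)cc3ccc(O[Si](C)(C)C(C)(C)C)c1c23)C(=O)N=[N+]=[N-] | intermediate (precursor of the key step)
11 | (2S)-2-(2-bromo-6-methoxyphenyl)-3-(tert-butyldimethylsilyloxy)-2-isocyanato-7-methyl-2H-naphtho[1,8-bc]furan | COc1cccc(Br)c1[C@]1(Oc2cc(C)cc3ccc(O[Si](C)(C)C(C)(C)C)c1c23)N=C=O | intermediate (not isolated)
12 | (1R)-3'-(tert-butyldimethylsilyloxy)-7-methoxy-7'-methylspiro[isoindoline-1,2'-naphtho[1,8-bc]furan]-3-one | COc1cccc2c1[C@]1(Oc3cc(C)cc4ccc(O[Si](C)(C)C(C)(C)C)c1c34)NC2=O | intermediate (product of the key step)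
13 | tert-butyl(2-iodoethoxy)dimethylsilane | CC(C)(C)[Si](C)(C)OCCI | starting material
14 | (1R)-3'-(tert-butyldimethylsilyloxy)-2-[2-(tert-butyldimethylsilyloxy)ethyl]-7-methoxy-7'-methylspiro[isoindoline-1,2'-naphtho[1,8-bc]furan]-3-one | COc1cccc2c1[C@]1(Oc3cc(C)cc4ccc(O[Si](C)(C)C(C)(C)C)c1c34)N(CCO[Si](C)(C)C(C)(C)C)C2=O | intermediate
15 | (1S)-3'-hydroxy-2-(2-hydroxyethyl)-7-methoxy-7'-methylspiro[isoindoline-1,2'-naphtho[1,8-bc]furan]-3-one | COc1cccc2c1[C@]1(Oc3cc(C)cc4ccc(O)c1c34)N(CCO)C2=O | target

## Step count and least certain steps

Total: 9 steps. Longest linear sequence: 9 steps (1 → 15).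

**Step 7 (key step).** The most likely failures are:
- loss of configuration by reversible ionisation of the α-aryloxy isocyanate in the polar, Lewis-acidic medium (manganese salts in DMF);
- consumption of the isocyanate by nickel-mediated oligomerisation;
- protodebromination, if oxidative addition beside the quaternary carbon is slow.

Fallback: the same C–C bond is made through an aryllithium instead of nickel. Setting out from 10, the Curtius rearrangement is run in toluene at 80 °C and the isocyanate is trapped with dimethylamine to give the N,N-dimethylurea F1. Deprotonation of the N–H with MeLi and bromine–lithium exchange with t-BuLi in THF at −78 °C should then trigger a Parham-type anionic cyclisation onto the urea carbonyl with loss of dimethylamide. This returns to the route at 12.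

**Step 4.** The closure is known for ortho C–H bonds of tertiary alcohols and is here transferred to a peri C–H. The crowded palladium alkoxide may undergo β-aryl elimination (a retro-Friedel–Crafts fragmentation) faster than palladation, or the electron-rich silyloxynaphthalene may be oxidised by PhI(OAc)2.

Fallback: a metal-free oxidative cyclisation that sets out from 7 and returns at 8. The trivalent iodine reagent PhI(OCOCF3)2 in (CF3)2CHOH at low temperature oxidises the silyloxynaphthalene to its cation radical. The tertiary hydroxyl, which can reach only C8, adds, and further oxidation with loss of a proton gives the ether. No palladium alkoxide is involved, so β-aryl elimination is not possible. This detour makes no new compound (F0).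

**Step 2.** Both faces of the ketone are screened by the ortho substituents of the twisted ring A. The addition may therefore be slow, facial discrimination may be poor, and reversal of the addition under the basic catalyst may erode the enantiomeric purity.

Fallback: stereocontrol is replaced by resolution. Setting out from 4 and 5, the bromomagnesium naphthoxide of 5 (EtMgBr, CH2Cl2) delivers the chelated keto ester to C1 and gives the racemic hydroxy ester F2. Silylation as in step 3 gives the racemic silyl ether F3, which is no longer prone to reversal. Preparative chromatography on a chiral stationary phase then separates the (S)-enantiomer, which is 7, where the route is rejoined.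

**Step 8.** The nitrogen is flanked by the spiro carbon. Substitution may therefore lose to O-alkylation of the ambident anion, to E2 elimination of the β-silyloxy iodide, or to loss of the aryl silyl group followed by alkylation of the naphthoxide.

Fallback: a more reactive electrophile that cannot eliminate. Setting out from 12, alkylation with ethyl bromoacetate (KN(SiMe3)2, THF) gives the N-acetate ester F4. LiBH4 in THF reduces the ester, leaving the lactam untouched, to the N-(2-hydroxyethyl) mono-silyl ether F5. The buffered fluoride conditions of step 9 then remove the remaining silyl group, and the route is rejoined at 15.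

## Further compounds

F1 | step 7 | 3-[(2S)-2-(2-bromo-6-methoxyphenyl)-3-(tert-butyldimethylsilyloxy)-7-methyl-2H-naphtho[1,8-bc]furan-2-yl]-1,1-dimethylurea | COc1cccc(Br)c1[C@]1(Oc2cc(C)cc3ccc(O[Si](C)(C)C(C)(C)C)c1c23)NC(=O)N(C)C
F0 | step 4 | none | none
F2 | step 2 | racemic tert-butyl 2-(2-bromo-6-methoxyphenyl)-2-hydroxy-2-(2-hydroxy-6-methylnaphthalen-1-yl)acetate | COc1cccc(Br)c1C(O)(C(=O)OC(C)(C)C)c1c(O)ccc2cc(C)ccc12
F3 | step 2 | racemic tert-butyl 2-(2-bromo-6-methoxyphenyl)-2-[2-(tert-butyldimethylsilyloxy)-6-methylnaphthalen-1-yl]-2-hydroxyacetate | COc1cccc(Br)c1C(O)(C(=O)OC(C)(C)C)c1c(O[Si](C)(C)C(C)(C)C)ccc2cc(C)ccc12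
F4 | step 8 | ethyl 2-[(1R)-3'-(tert-butyldimethylsilyloxy)-7-methoxy-7'-methyl-3-oxospiro[isoindoline-1,2'-naphtho[1,8-bc]furan]-2-yl]acetate | COc1cccc2c1[C@]1(Oc3cc(C)cc4ccc(O[Si](C)(C)C(C)(C)C)c1c34)N(CC(=O)OCC)C2=O
F5 | step 8 | (1R)-3'-(tert-butyldimethylsilyloxy)-2-(2-hydroxyethyl)-7-methoxy-7'-methylspiro[isoindoline-1,2'-naphtho[1,8-bc]furan]-3-one | COc1cccc2c1[C@]1(Oc3cc(C)cc4ccc(O[Si](C)(C)C(C)(C)C)c1c34)N(CCO)C2=O
A1 | alternative 1 | spiro benzofuran-3-one aldehyde: N-[2-(tert-butyldimethylsilyloxy)ethyl]-7-methoxy isoindolinone spiro-fused at C2 of 6-methyl-4-(3-oxopropyl)benzofuran-3-one | COc1cccc2c1[C@]1(Oc3cc(C)cc(CCC=O)c3C1=O)N(CCO[Si](C)(C)C(C)(C)C)C2=O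
A2 | alternative 1 | tricyclic α-ketol from the benzoin closure (carbinol configuration not defined) | COc1cccc2c1[C@]1(Oc3cc(C)cc4CCC(=O)C1(O)c34)N(CCO[Si](C)(C)C(C)(C)C)C2=O
A3 | alternative 2 | methyl 2-{2-[2-(tert-butyldimethylsilyloxy)ethyl]-7-methoxy-3-oxoisoindolin-1-ylidene}acetate | COC(=O)C=C1N(CCO[Si](C)(C)C(C)(C)C)C(=O)c2cccc(OC)c21
A4 | alternative 2 | 5-methylcyclohexane-1,3-dione | CC1CC(=O)CC(=O)C1
A5 | alternative 2 | spiro dihydrofuran-fused cyclohexenone ester (ester- and methyl-bearing carbons as mixtures) | COc1cccc2c1[C@]1(OC3=C(C1C(=O)OC)C(=O)CC(C)C3)N(CCO[Si](C)(C)C(C)(C)C)C2=O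
A6 | alternative 3 | N-[2-(tert-butyldimethylsilyloxy)ethyl]-N-[3-(tert-butyldimethylsilyloxy)-2-(methoxyethynyl)-7-methyl-2H-naphtho[1,8-bc]furan-2-yl]propiolamide | COC#C[C@]1(Oc2cc(C)cc3ccc(O[Si](C)(C)C(C)(C)C)c1c23)N(CCO[Si](C)(C)C(C)(C)C)C(=O)C#C
A7 | alternative 3 | acetylene | C#C
A8 | alternative 3 | bis-silyl ether of the target (identical with 14) | COc1cccc2c1[C@]1(Oc3cc(C)cc4ccc(O[Si](C)(C)C(C)(C)C)c1c34)N(CCO[Si](C)(C)C(C)(C)C)C2=O
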